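The 2,3-dihydro-4H-pyran-4-one ring is disconnected at O1–C2 and C3–C4: its O1–C2(H)(CH3)–C3H2 unit is a 1,2-diol fragment and its O1–C6=C5–C4(=O) unit a 3-alkoxyacrylate. In one operation a 3-lithio-3-methoxyacrylate (a 1,4-C,O-dinucleophile) is annulated onto (S)-propane-1,2-diol cyclic sulfate: C-alkylation at CH2, then O-alkylation at the secondary carbon with inversion, giving (R)-4-methoxy-6-methyl-5,6-dihydropyran-2-one. Acetate enolate addition and acid turn this lactone into the dihydropyranone acetic ester. A Knoevenagel–lactonization with a hexasubstituted salicylaldehyde builds the coumarin last. The same cyclic sulfate, opened by an aryllithium and hydrolysed with retention, supplies the (S)-2-hydroxypropyl side chain.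

Key step: step 2

Assumption: compound 19 is drawn as the open hydroxy aldehyde; it is expected to rest mainly as its six-membered lactol, which reacts through the open form.

Step 1
Reactants: 1 (S)-propane-1,2-diol
Product: 3 (4S)-4-methyl-1,3,2-dioxathiolane 2,2-dioxide, via cyclic sulfite 2 (not isolated)
Conditions: SOCl2, CH2Cl2, 0 → 40 °C; then RuCl3·3H2O (cat.), NaIO4, MeCN/H2O, 0 °C
Reagents that add atoms: thionyl chloride O=S(Cl)Cl; sodium periodate [Na+].[O-]I(=O)(=O)=O
Why: Cyclic sulfite formation from the 1,2-diol followed by ruthenium-catalysed oxidation at sulfur (RuO4 from RuCl3 and NaIO4) is the standard two-stage synthesis of 1,2-diol cyclic sulfates and breaks no C–O bond, so the (S)-centre is kept.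

Step 2
Reactants: 4 methyl (2E)-3-methoxyprop-2-enoate; 3 (4S)-4-methyl-1,3,2-dioxathiolane 2,2-dioxide
Product: 7 (6R)-4-methoxy-6-methyl-5,6-dihydro-2H-pyran-2-one, via vinyllithium 5 (not isolated), via alkyl sulfate 6 (not isolated)
Conditions: LiN(iPr)2, THF, −90 °C; then 3, −78 → 20 °C; then 60 °C
Reagents that add atoms: none
Why: Proposed new method: LiN(iPr)2 removes the vinylic 3-H of 4 that lies cis to the ester (carbonyl-chelated vinyllithium 5), and this carbanion opens cyclic sulfate 3 at its unhindered CH2 by SN2 to give the secondary alkyl sulfate 6 (new bond C4–C5 of 7, later C4–C3 of the dihydropyranone). On heating, the electron-rich carbonyl oxygen of the vinylogous carbonate, held next to the sulfate-bearing carbon by the E double bond, displaces sulfate in a 6-exo-tet SN2 O-alkylation (new bond O1–C6 of 7, later O1–C2), and the O-methyl lactonium ion formed hands its methyl group to the departing sulfate. The closest known reaction types are the butenolide annulation of 3-lithio-3-alkoxyacrylates with aldehydes and the two-fold nucleophilic displacement on 1,2-diol cyclic sulfates; the O-alkylative lactonization of a sulfate monoester is the untested part. No stereocentre is created: the (S)-carbinol carbon of 3 is relayed and inverted by the backside attack of oxygen to (R)-C6 of 7. The step needs C-attack at the primary carbon before O-attack at the secondary one, which the steric bias of 3 and the far higher nucleophilicity of the vinyllithium secure, and complete ring closure before aqueous work-up, since hydrolysis of 6 would give the lactone with retention; unreacted 6 is a salt that stays in the water layer.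

Step 3
Reactants: 7 (6R)-4-methoxy-6-methyl-5,6-dihydro-2H-pyran-2-one; 8 ethyl acetate
Product: 11 ethyl 2-[(2R)-2-methyl-4-oxo-3,4-dihydro-2H-pyran-6-yl]acetate, via lithium enolate 9 (not isolated), via hydroxy keto ester 10 (not isolated)
Conditions: 8, LiN(iPr)2, THF, −78 °C; CeCl3; then 7, −78 → −20 °C; then 1 M HCl, THF, 20 °C
Reagents that add atoms: water O
Why: Crossed Claisen-type 1,2-addition of the cerium-modified acetate enolate to the lactone carbonyl (CeCl3 curbs γ-deprotonation and conjugate addition–elimination) gives hydroxy keto ester 10, which in acid recloses through the same secondary oxygen, dehydrates and hydrolyses its methyl enol ether to the vinylogous ester, the known way from 4-alkoxy-5,6-dihydropyran-2-ones to 2,3-dihydropyran-4-ones; no bond to the stereocentre is broken.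

Step 4
Reactants: 12 2,4-dihydroxy-3-methylbenzaldehyde
Product: 13 5-bromo-2,4-dihydroxy-3-methylbenzaldehyde
Conditions: NBS, MeCN, 0 → 20 °C
Reagents that add atoms: N-bromosuccinimide O=C1CCC(=O)N1Br
Why: Electrophilic aromatic bromination is directed to C5, the only free position activated by both hydroxyl groups (para to 2-OH, ortho to 4-OH), whereas C6 is meta to both.

Step 5
Reactants: 13 5-bromo-2,4-dihydroxy-3-methylbenzaldehyde
Product: 14 5-bromo-2,4-bis(methoxymethoxy)-3-methylbenzaldehyde
Conditions: NaH, MOMCl, DMF, 0 → 20 °C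
Reagents that add atoms: chloromethyl methyl ether COCCl
Why: Williamson etherification of the bis-phenoxide (NaH also frees the hydrogen-bonded 2-OH) installs MOM acetals that withstand palladium catalysis and organolithiums and fall off in dilute acid.

Step 6
Reactants: 14 5-bromo-2,4-bis(methoxymethoxy)-3-methylbenzaldehyde
Product: 15 2,4-bis(methoxymethoxy)-3,5-dimethylbenzaldehyde
Conditions: trimethylboroxine, Pd(dppf)Cl2 (cat.), K2CO3, 1,4-dioxane/H2O, 90 °C
Reagents that add atoms: trimethylboroxine CB1OB(C)OB(C)O1
Why: Suzuki–Miyaura methylation of the aryl bromide with trimethylboroxine under zerovalent palladium catalysis tolerates the aldehyde and the MOM ethers and completes the C3/C5 dimethyl pattern.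

Step 7
Reactants: 15 2,4-bis(methoxymethoxy)-3,5-dimethylbenzaldehyde; 3 (4S)-4-methyl-1,3,2-dioxathiolane 2,2-dioxide
Product: 19 2,4-dihydroxy-6-[(2S)-2-hydroxypropyl]-3,5-dimethylbenzaldehyde, via amino alkoxide 16 (not isolated), via aryllithium 17 (not isolated), via sulfate ester 18 (not isolated)
Conditions: LiN(Me)CH2CH2NMe2 (from Me2NCH2CH2NHMe, nBuLi), THF, −20 °C; nBuLi, −20 °C; then 3, −78 → 0 °C; then 1 M H2SO4, THF, 40 °C
Reagents that add atoms: none
Why: Directed ortho-metalation: the aldehyde is masked in situ as a chelating lithium α-amino alkoxide that steers butyllithium to the only ring hydrogen (C6), the aryllithium opens cyclic sulfate 3 at its CH2 group by SN2, and dilute acid then cleaves the sulfate monoester at S–O (retention, so the (S)-centre of 3 is carried over unchanged), removes both MOM groups and releases the aldehyde.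

Step 8
Reactants: 19 2,4-dihydroxy-6-[(2S)-2-hydroxypropyl]-3,5-dimethylbenzaldehyde; 11 ethyl 2-[(2R)-2-methyl-4-oxo-3,4-dihydro-2H-pyran-6-yl]acetate
Product: 21 7-hydroxy-5-[(2S)-2-hydroxypropyl]-6,8-dimethyl-3-[(2R)-2-methyl-4-oxo-3,4-dihydro-2H-pyran-6-yl]-2H-chromen-2-one, via arylidene ester 20 (not isolated)
Conditions: piperidine (cat.), AcOH (cat.), EtOH, 60 °C
Reagents that add atoms: none
Why: Knoevenagel condensation of the vinylogous malonate-type CH2 of 11 (flanked by the ester and the β-carbon of the enone) with the aldehyde form of 19, then lactonization of the ortho-phenol onto the ethyl ester, builds the coumarin; arylidene E/Z isomers and any isochroman formed by reversible addition of the side-chain hydroxyl drain into the irreversible lactonization, no stereocentre is formed and the buffered amine is mild enough to leave the β-alkoxy ketone centre intact.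

Compound list

1 | (S)-propane-1,2-diol | C[C@H](O)CO | starting material
2 | (4S)-4-methyl-1,3,2-dioxathiolane 2-oxide (cyclic sulfite, either configuration at sulfur) | C[C@H]1COS(=O)O1 | intermediate
3 | (4S)-4-methyl-1,3,2-dioxathiolane 2,2-dioxide (cyclic sulfate) | C[C@H]1COS(=O)(=O)O1 | intermediate
4 | methyl (2E)-3-methoxyprop-2-enoate | CO/C=C/C(=O)OC | starting material
5 | methyl (2E)-3-lithio-3-methoxyprop-2-enoate (lithium cis to the ester group) | CO/C([Li])=C/C(=O)OC | intermediate
6 | lithium (2S,4E)-4,6-dimethoxy-6-oxohex-4-en-2-yl sulfate | CO/C(C[C@H](C)OS(=O)(=O)[O-])=C/C(=O)OC.[Li+] | intermediate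
7 | (6R)-4-methoxy-6-methyl-5,6-dihydro-2H-pyran-2-one | COC1=CC(=O)O[C@H](C)C1 | intermediate
8 | ethyl acetate | CCOC(C)=O | starting material
9 | lithium 1-ethoxyethen-1-olate (lithium enolate of ethyl acetate) | [Li+].[O-]C(=C)OCC | intermediate
10 | ethyl (4E,7R)-7-hydroxy-5-methoxy-3-oxooct-4-enoate | CCOC(=O)CC(=O)/C=C(OC)\C[C@@H](C)O | intermediate
11 | ethyl 2-[(2R)-2-methyl-4-oxo-3,4-dihydro-2H-pyran-6-yl]acetate | CCOC(=O)CC1=CC(=O)C[C@@H](C)O1 | intermediate
12 | 2,4-dihydroxy-3-methylbenzaldehyde | Cc1c(O)ccc(C=O)c1O | starting material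
13 | 5-bromo-2,4-dihydroxy-3-methylbenzaldehyde | Cc1c(O)c(Br)cc(C=O)c1O | intermediate
14 | 5-bromo-2,4-bis(methoxymethoxy)-3-methylbenzaldehyde | COCOc1c(C)c(OCOC)c(Br)cc1C=O | intermediate
15 | 2,4-bis(methoxymethoxy)-3,5-dimethylbenzaldehyde | COCOc1c(C)c(OCOC)c(C)cc1C=O | intermediate
16 | lithium α-amino alkoxide formed from 15 and LiN(Me)CH2CH2NMe2 at the formyl carbon | COCOc1c(C)c(OCOC)c(C)cc1C([O-])N(C)CCN(C)C.[Li+] | intermediate
17 | 6-lithio derivative of amino alkoxide 16 | COCOc1c(C)c(OCOC)c(C)c([Li])c1C([O-])N(C)CCN(C)C.[Li+] | intermediate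
18 | dilithium salt of the 6-[(2S)-2-(sulfonatooxy)propyl] derivative of amino alkoxide 16 | COCOc1c(C)c(OCOC)c(C)c(C[C@H](C)OS(=O)(=O)[O-])c1C([O-])N(C)CCN(C)C.[Li+].[Li+] | intermediate
19 | 2,4-dihydroxy-6-[(2S)-2-hydroxypropyl]-3,5-dimethylbenzaldehyde (open form of (3S)-3,5,7-trimethyl-3,4-dihydro-1H-isochromene-1,6,8-triol) | C[C@H](O)Cc1c(C)c(O)c(C)c(O)c1C=O | intermediate
20 | ethyl (2Z)-3-{2,4-dihydroxy-6-[(2S)-2-hydroxypropyl]-3,5-dimethylphenyl}-2-[(2R)-2-methyl-4-oxo-3,4-dihydro-2H-pyran-6-yl]prop-2-enoate | CCOC(=O)/C(C1=CC(=O)C[C@@H](C)O1)=C\c1c(O)c(C)c(O)c(C)c1C[C@H](C)O | intermediate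
21 | 7-hydroxy-5-[(2S)-2-hydroxypropyl]-6,8-dimethyl-3-[(2R)-2-methyl-4-oxo-3,4-dihydro-2H-pyran-6-yl]-2H-chromen-2-one | Cc1c(O)c(C)c2oc(=O)c(C3=CC(=O)C[C@@H](C)O3)cc2c1C[C@H](C)O | target

Total steps: 8. Longest linear sequence: 5 steps (12 → 13 → 14 → 15 → 19 → 21); the pyranone branch (1 → 3 → 7 → 11) joins in step 8.

Steps most likely to fail

Step 2 (the step labelled as a proposed new method). The vinyllithium may decompose or self-condense before C-alkylation. The O-alkylative ring closure may also be sluggish, which would leave the sulfate to be hydrolysed with retention and erode the enantiomeric purity. The fallback uses known chemistry only; it sets out from ethyl acetate 8 and returns at 7. Lithium enolate 9 (3 equiv, THF, −78 → −20 °C) is acylated by commercial ethyl (R)-3-hydroxybutanoate in a crossed Claisen condensation to give ethyl (5R)-5-hydroxy-3-oxohexanoate F1. K2CO3 in MeOH followed by HCl lactonizes it to (6R)-6-methyloxane-2,4-dione F2. Me2SO4, K2CO3, acetone then O-methylates the enol to 7. The stereocentre is bought in the (R)-form and its C–O bond is never broken.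

Step 8. Condensation of the hindered, electron-rich lactol with the only moderately acidic vinylogous methylene may be slow. The arylidene may be trapped by the side-chain hydroxyl as an isochroman. Configuration at C2 of the dihydropyranone may be lost through amine-induced retro-oxa-Michael ring opening. The fallback sets out from hydroxy keto ester 10, isolated by quenching step 3 with pH 7 buffer instead of acid, and returns at 21. The much more acidic β-keto ester 10 is condensed with 19 (piperidine, AcOH, EtOH, 20 °C) to 7-hydroxy-3-[(2E,5R)-5-hydroxy-3-methoxyhex-2-enoyl]-5-[(2S)-2-hydroxypropyl]-6,8-dimethyl-2H-chromen-2-one F3, in which the stereocentre is a plain secondary alcohol that cannot ring-open. TFA in wet CH2Cl2 then closes the dihydropyranone by hemiketalization, dehydration and enol ether hydrolysis to give 21, so the sensitive β-alkoxy ketone never meets base.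

Step 7. Lateral (benzylic) lithiation next to the MOM ethers may compete with ring lithiation. Ring lithiation of the crowded arene may be incomplete. Residual butyllithium consumes the cyclic sulfate, so an excess of 3 is needed. The electron-rich lactol may also self-condense in acid. The fallback sets out from aldehyde 15 and returns at 19. NaClO2, NaH2PO4, 2-methylbut-2-ene (Pinnick oxidation) gives 2,4-bis(methoxymethoxy)-3,5-dimethylbenzoic acid F4. (COCl)2 followed by Et2NH gives N,N-diethyl-2,4-bis(methoxymethoxy)-3,5-dimethylbenzamide F5, whose tertiary amide is a far stronger ortho director. sBuLi, TMEDA, THF, −78 °C, then 3, then warm 1 M H2SO4 hydrolyses the sulfate, removes the MOM groups and lactonizes with loss of diethylamine, giving (3S)-6,8-dihydroxy-3,5,7-trimethyl-3,4-dihydro-1H-isochromen-1-one F6. iBu2AlH, CH2Cl2, −78 °C reduces the lactone to the lactol, which is 19.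

Further compounds
F1 | step 2 | ethyl (5R)-5-hydroxy-3-oxohexanoate | CCOC(=O)CC(=O)C[C@@H](C)O
F2 | step 2 | (6R)-6-methyloxane-2,4-dione | C[C@@H]1CC(=O)CC(=O)O1
F3 | step 8 | 7-hydroxy-3-[(2E,5R)-5-hydroxy-3-methoxyhex-2-enoyl]-5-[(2S)-2-hydroxypropyl]-6,8-dimethyl-2H-chromen-2-one | CO/C(C[C@@H](C)O)=C/C(=O)c1cc2c(C[C@H](C)O)c(C)c(O)c(C)c2oc1=O
F4 | step 7 | 2,4-bis(methoxymethoxy)-3,5-dimethylbenzoic acid | COCOc1c(C)c(OCOC)c(C)cc1C(=O)O
F5 | step 7 | N,N-diethyl-2,4-bis(methoxymethoxy)-3,5-dimethylbenzamide | CCN(CC)C(=O)c1cc(C)c(OCOC)c(C)c1OCOC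
F6 | step 7 | (3S)-6,8-dihydroxy-3,5,7-trimethyl-3,4-dihydro-1H-isochromen-1-one | C[C@H]1Cc2c(C)c(O)c(C)c(O)c2C(=O)O1
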